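Start from X: the north-east flask, the one asked about, shows 1% of its charge at 15.0 min and 11% at 40.0 min.

in all of them: D 200 mM (held); Z 35 mM
- north-east: L 1.4 M; the very flask that is asked about, followed so far
- south-west: L 0.94 M; run made earlier
- flask: L 1.4 M; time 3.0 h

north-east run (percent of the L charged)

| time / min | X / % |
|---|---|
| 3.00 | 0 |
| 6.00 | 0 |
| 15.0 | 1 |
| 40.0 | 11 |

south-west run (percent of the L charged)

| time / h | X / % |
|---|---|
| 0.250 | 5 |
| 0.500 | 11 |
| 1.33 | 22 |
| 3.00 | 14 |

(scatter of a reading: 2 percentage points)

- how much X there is at 3.0 h, in percent of the L charged
- concentration of J in solution at 3.0 h, in percent of saturation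

- solid, in amounts per volume of the solution: L
- at the start none of L is in solution
- at the start none of D is in solution
- J is what D becomes in solution

Read from these two readings, with their scatter, that rise amounts to 5.60 mM min⁻¹. Call it the feed, the rate at which L leaves the solid and turns over. Take dissolving as the rate-limiting step, with a feed that does not depend on the amount of solid.

Now face the clash. A feed of 5.60 mM min⁻¹ that does not depend on the solid should keep adding X, yet the south-west flask reads 22% at 1.33 h and 14% at 3.00 h. Clear it with the life of each charge:

north-east: 1.4 M / 5.60 mM min⁻¹ = 4.17 h

south-west: 0.94 M / 5.60 mM min⁻¹ = 2.80 h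

The south-west life is shorter than its last reading time, so on this estimate the south-west flask is past its feed at that last reading. The north-east life is longer than 3.0 h, so on this estimate the north-east flask is still being fed at the asked time.

While solid lasts, both flasks should run alike in mM. The south-west reading at 1.33 h is 207 mM:

207 mM / 1.4 M = 14.8%

My own reckoning takes this as an estimate from below for north-east X at 3.0 h, not a point value, and it carries the scatter of the reading.

The forecast gives 16% of X, just above my estimate, and [J] at 85% of saturation, holding that “each mM counts for less as a percent of the charge”.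

The flask gives 22.5% of X and [J] at 35.3% of saturation.

    L ⇌ Q, rate k1*(cs1 - [Q]) while solid is left; crystals form when [Q] > cs1 (solubility = 0.440 M, k = 0.0160 min⁻¹)
    D ⇌ J, rate k2*(csat - [J]) (kL = 0.0930 min⁻¹)
    J + X → E (k = 0.260 M⁻¹ min⁻¹)
    Q + J + Z → Z + X (k = 57.0 M⁻² min⁻¹)

Reckoned at the feed of 5.60 mM min⁻¹, this flask and the neighbour with 0.14 M of Z in place of 35 mM share the life of 4.17 h, longer than 3.0 h, and at 3.0 h this flask holds 17.3% of its L as solid, while the neighbour has 13% of its L left, solid or dissolved, and 26.9% of X. At 3.00 h in this flask, where [J] stands at 0.0707 M, J has a half-life of 0.13 h by the making of X, of like size to 0.14 h by the loss of J + X to E, and both are short against 3.0 h.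

Readings and results were generated by integration for an exercise, and the scatter is random.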